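**Retrosynthetic overview**
1. Target 20 ⇐ (2S)-bis-MOM ether 19; the acetal cleavage comes last.
2. Key disconnection C2–C1′ (ring C to ring B): enantioconvergent nickel/photoredox decarboxylative arylation joins the 4-oxochroman-2-yl radical from racemic acid 13 with aryl iodide 18. This step alone sets C2.
3. 13 ⇐ acetophenone 10 + glyoxylic acid: aldol condensation, then oxa-Michael closure of ring C on the only free phenol, which fixes the prenyl group at C8.
4. 10 ⇐ resorcinol: MOM protection, C–H borylation/oxidation (third oxygen), ortho-prenylation, ortho-formylation, methyl addition/oxidation. 18 ⇐ 4-iodophenol: ortho-prenylation, then chromene annulation with prenal.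
5. Ring order: ring A (from resorcinol) → ring C (pyranone); separately ring B with its fused pyran ring D; the two halves are joined last at C2.

Assumption: the (S,S)-enantiomer of the cyano-bis(oxazoline) ligand is taken to give the 2S product in step 9; its antipode is used if the sense of induction is found to be opposite.

**Step 1**
Reactants: 1 resorcinol
Product: 2 1,3-bis(methoxymethoxy)benzene
Conditions: NaH (2.4 equiv), MOMCl (2.4 equiv), DMF, 0 °C → rt
Reagents that add atoms: chloromethyl methyl ether, COCCl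
Why: Williamson-type O-alkylation of the bis-phenoxide; the MOM ethers steer the later C–H borylation and stay on as the protecting groups of O5 and O7.

**Step 2**
Reactants: 2 1,3-bis(methoxymethoxy)benzene
Product: 4 3,5-bis(methoxymethoxy)phenol, via pinacol arylboronate 3 (not isolated)
Conditions: [Ir(OMe)(cod)]2 (1.5 mol %), 4,4'-di-tert-butyl-2,2'-bipyridine (3 mol %), B2pin2 (0.6 equiv), THF, 80 °C; then 30% H2O2, aq NaOH, 0 °C
Reagents that add atoms: bis(pinacolato)diboron, CC1(C)OB(OC1(C)C)B1OC(C)(C)C(C)(C)O1; hydrogen peroxide, OO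
Why: Sterically governed iridium-catalysed C–H borylation (Hartwig–Miyaura type) takes the only C–H not ortho to an OMOM group (C5), and oxidation of the C–B bond gives the phenol oxygen that becomes O1.

**Step 3**
Reactants: 4 3,5-bis(methoxymethoxy)phenol; 5 prenyl bromide
Product: 6 3,5-bis(methoxymethoxy)-2-(3-methylbut-2-en-1-yl)phenol
Conditions: NaH (1.05 equiv), toluene, 0 °C; then 5 (1.0 equiv), rt, 16 h
Reagents that add atoms: none
Why: Ortho-C-allylation of the tight sodium phenoxide ion pair in a non-polar solvent (both ortho carbons are equivalent) gives a phenol with one free OH and one free ortho C–H, which fixes the later 8-prenyl regiochemistry.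

**Step 4**
Reactants: 6 3,5-bis(methoxymethoxy)-2-(3-methylbut-2-en-1-yl)phenol
Product: 8 2-hydroxy-4,6-bis(methoxymethoxy)-3-(3-methylbut-2-en-1-yl)benzaldehyde, via salicyl alcohol 7 (not isolated)
Conditions: MgCl2 (1.5 equiv), Et3N (3.8 equiv), (CH2O)n (6 equiv), MeCN, reflux, 3 h; aq citric acid work-up
Reagents that add atoms: paraformaldehyde (formaldehyde), C=O
Why: Magnesium-mediated ortho-specific formylation (Casnati–Skattebøl): the magnesium phenoxide delivers formaldehyde to the single free ortho carbon, and the benzylic alkoxide 7 is oxidised by a second formaldehyde through hydride transfer, under base-only conditions that spare MOM and prenyl groups.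

**Step 5**
Reactants: 8 2-hydroxy-4,6-bis(methoxymethoxy)-3-(3-methylbut-2-en-1-yl)benzaldehyde
Product: 10 1-[2-hydroxy-4,6-bis(methoxymethoxy)-3-(3-methylbut-2-en-1-yl)phenyl]ethan-1-one, via bromomagnesium alkoxide 9 (not isolated)
Conditions: MeMgBr (3 equiv), THF, 0 °C → rt; then 1,1'-(azodicarbonyl)dipiperidine (1.5 equiv), 0 °C → rt; aq NH4Cl
Reagents that add atoms: methylmagnesium bromide, C[Mg]Br
Why: Grignard addition to the aldehyde followed in the same flask by Mukaiyama oxidation of the bromomagnesium alkoxide (hydride transfer to the azo compound), which avoids isolating the labile electron-rich benzylic alcohol.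

**Step 6**
Reactants: 10 1-[2-hydroxy-4,6-bis(methoxymethoxy)-3-(3-methylbut-2-en-1-yl)phenyl]ethan-1-one; 11 glyoxylic acid (monohydrate)
Product: 13 rac-5,7-bis(methoxymethoxy)-8-(3-methylbut-2-en-1-yl)-4-oxochromane-2-carboxylic acid, via aroylacrylic acid 12 (not isolated)
Conditions: 11 (1.5 equiv), pyrrolidine (2.5 equiv), MeOH, 50 °C, 12 h; then aq citric acid to pH 4
Reagents that add atoms: none
Why: Pyrrolidine-mediated aldol condensation (Kabbe-type) gives aroylacrylic acid 12, whose only free phenol closes ring C by 6-endo oxa-Michael addition at the carbon β to the ketone; C2 is formed racemic and is reset in step 9.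

**Step 7**
Reactants: 14 4-iodophenol; 5 prenyl bromide
Product: 15 4-iodo-2-(3-methylbut-2-en-1-yl)phenol
Conditions: NaH (1.05 equiv), toluene, 0 °C; then 5 (1.0 equiv), rt, 16 h
Reagents that add atoms: none
Why: Ortho-C-allylation of the sodium phenoxide in a non-polar solvent, with the para position blocked by iodine.

**Step 8**
Reactants: 15 4-iodo-2-(3-methylbut-2-en-1-yl)phenol; 16 3-methylbut-2-enal
Product: 18 6-iodo-2,2-dimethyl-8-(3-methylbut-2-en-1-yl)-2H-chromene, via ortho-quinone methide 17 (not isolated)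
Conditions: PhB(OH)2 (1.0 equiv), AcOH (cat.), toluene, reflux, Dean–Stark, 24 h
Reagents that add atoms: none
Why: Phenylboronic acid-templated ortho-selective condensation of the phenol with the enal gives ortho-quinone methide 17, which closes ring D by oxa-6π electrocyclisation (chromene annulation).

**Step 9**
Reactants: 13 rac-5,7-bis(methoxymethoxy)-8-(3-methylbut-2-en-1-yl)-4-oxochromane-2-carboxylic acid (1.5 equiv); 18 6-iodo-2,2-dimethyl-8-(3-methylbut-2-en-1-yl)-2H-chromene
Product: 19 (2S)-2-[2,2-dimethyl-8-(3-methylbut-2-en-1-yl)-2H-chromen-6-yl]-5,7-bis(methoxymethoxy)-8-(3-methylbut-2-en-1-yl)chroman-4-one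
Conditions: NiCl2(dme) (10 mol %), (S,S)-2,2-bis[4-(4-tert-butylphenyl)-4,5-dihydro-1,3-oxazol-2-yl]acetonitrile (12 mol %), [Ir(dF(CF3)ppy)2(dtbbpy)]PF6 (2 mol %), Cs2CO3 (0.75 equiv), DME/DMF 4:1, blue LEDs (450 nm), 15 °C, 36 h, degassed
Reagents that add atoms: none
Why: Proposed new method: the excited iridium photocatalyst oxidises the caesium carboxylate of 13, loss of CO2 gives the planar α-oxy 4-oxochroman-2-yl radical, this is captured by the chiral aryl–nickel species formed from 18 and zerovalent nickel, and C–C reductive elimination from trivalent nickel sets C2; since both enantiomers of 13 give the same radical the coupling is enantioconvergent and the ligand fixes 2S, and the only base is the carboxylate itself, which limits retro-oxa-Michael racemisation; the closest known reaction types are the nickel/photoredox enantioselective decarboxylative arylation of α-amino acids and the nickel-catalysed enantioselective arylation of α-oxy radicals of cyclic ethers.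

**Step 10**
Reactants: 19 (2S)-2-[2,2-dimethyl-8-(3-methylbut-2-en-1-yl)-2H-chromen-6-yl]-5,7-bis(methoxymethoxy)-8-(3-methylbut-2-en-1-yl)chroman-4-one
Product: 20 Maackiaflavanone B
Conditions: HCl (1.25 M in MeOH), THF, 40 °C, 3 h
Reagents that add atoms: none
Why: Acid-catalysed acetal exchange with methanol removes both MOM groups; the acid is kept mild so that C2, the two prenyl groups and the chromene are not touched (MOM deprotection).

**Compound list**
1 | resorcinol (benzene-1,3-diol) | Oc1cccc(O)c1 | starting material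
2 | 1,3-bis(methoxymethoxy)benzene | COCOc1cccc(OCOC)c1 | intermediate
3 | 2-[3,5-bis(methoxymethoxy)phenyl]-4,4,5,5-tetramethyl-1,3,2-dioxaborolane (not isolated) | COCOc1cc(OCOC)cc(c1)B1OC(C)(C)C(C)(C)O1 | intermediate
4 | 3,5-bis(methoxymethoxy)phenol | COCOc1cc(O)cc(OCOC)c1 | intermediate
5 | prenyl bromide (1-bromo-3-methylbut-2-ene) | CC(C)=CCBr | starting material
6 | 3,5-bis(methoxymethoxy)-2-(3-methylbut-2-en-1-yl)phenol | COCOc1cc(O)c(CC=C(C)C)c(OCOC)c1 | intermediate
7 | 2-(hydroxymethyl)-3,5-bis(methoxymethoxy)-6-(3-methylbut-2-en-1-yl)phenol, present as its magnesium salt (not isolated) | OCc1c(O)c(CC=C(C)C)c(OCOC)cc1OCOC | intermediate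
8 | 2-hydroxy-4,6-bis(methoxymethoxy)-3-(3-methylbut-2-en-1-yl)benzaldehyde | O=Cc1c(O)c(CC=C(C)C)c(OCOC)cc1OCOC | intermediate
9 | bis(bromomagnesium) salt of racemic 2-(1-hydroxyethyl)-3,5-bis(methoxymethoxy)-6-(3-methylbut-2-en-1-yl)phenol (not isolated) | CC(O[Mg]Br)c1c(O[Mg]Br)c(CC=C(C)C)c(OCOC)cc1OCOC | intermediate
10 | 1-[2-hydroxy-4,6-bis(methoxymethoxy)-3-(3-methylbut-2-en-1-yl)phenyl]ethan-1-one | CC(=O)c1c(O)c(CC=C(C)C)c(OCOC)cc1OCOC | intermediate
11 | glyoxylic acid (used as the monohydrate) | O=CC(=O)O | starting material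
12 | (E)-4-[2-hydroxy-4,6-bis(methoxymethoxy)-3-(3-methylbut-2-en-1-yl)phenyl]-4-oxobut-2-enoic acid (not isolated) | OC(=O)/C=C/C(=O)c1c(O)c(CC=C(C)C)c(OCOC)cc1OCOC | intermediate
13 | rac-5,7-bis(methoxymethoxy)-8-(3-methylbut-2-en-1-yl)-4-oxochromane-2-carboxylic acid | OC(=O)C1CC(=O)c2c(OCOC)cc(OCOC)c(CC=C(C)C)c2O1 | intermediate
14 | 4-iodophenol | Oc1ccc(I)cc1 | starting material
15 | 4-iodo-2-(3-methylbut-2-en-1-yl)phenol | CC(C)=CCc1cc(I)ccc1O | intermediate
16 | 3-methylbut-2-enal (prenal) | CC(C)=CC=O | starting material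
17 | 4-iodo-2-(3-methylbut-2-en-1-yl)-6-(3-methylbut-2-en-1-ylidene)cyclohexa-2,4-dien-1-one (not isolated) | O=C1C(CC=C(C)C)=CC(I)=CC1=CC=C(C)C | intermediate
18 | 6-iodo-2,2-dimethyl-8-(3-methylbut-2-en-1-yl)-2H-chromene | CC(C)=CCc1cc(I)cc2c1OC(C)(C)C=C2 | intermediate
19 | (2S)-2-[2,2-dimethyl-8-(3-methylbut-2-en-1-yl)-2H-chromen-6-yl]-5,7-bis(methoxymethoxy)-8-(3-methylbut-2-en-1-yl)chroman-4-one | CC(C)=CCc1cc([C@@H]2CC(=O)c3c(OCOC)cc(OCOC)c(CC=C(C)C)c3O2)cc2c1OC(C)(C)C=C2 | intermediate
20 | Maackiaflavanone B, (2S)-2-[2,2-dimethyl-8-(3-methylbut-2-en-1-yl)-2H-chromen-6-yl]-5,7-dihydroxy-8-(3-methylbut-2-en-1-yl)chroman-4-one | CC(C)=CCc1cc([C@@H]2CC(=O)c3c(O)cc(O)c(CC=C(C)C)c3O2)cc2c1OC(C)(C)C=C2 | target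

**Step count**
Total: 10 steps. Longest linear sequence: 8 steps (steps 1–6, 9, 10).

**Steps most likely to fail, with fallbacks**

Step 9 (radical arylation). The enantioselective capture of the α-oxy radical is unproven for this ring system and may give low ee. The fallback sets out from 13 and 18. The same radical decarboxylative arylation is run with the achiral ligand 4,4'-di-tert-butyl-2,2'-bipyridine on nickel, which gives the racemic bis-MOM flavanone F1. Kinetic resolution by asymmetric transfer hydrogenation with RuCl[(R,R)-TsDPEN](p-cymene) and HCO2H/Et3N, stopped near half conversion, reduces the 2R enantiomer to the (2R,4R)-cis-flavan-4-ol F2. F2 is separated by chromatography, and the unreacted 2S ketone is 19, where the route is rejoined.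

Step 6 (glyoxylic acid condensation). The hindered, chelated methyl ketone may condense slowly, or the acid may be hard to isolate. The fallback sets out from 10. Claisen condensation with dimethyl oxalate (NaH, THF) gives the cyclic hemiketal ester F3. Dehydration with catalytic pyridinium p-toluenesulfonate in toluene at 60 °C gives the chromone ester F4. Copper hydride 1,4-reduction with [CuH(PPh3)]6 and PhSiH3 in toluene gives the racemic chromanone ester F5. Saponification with LiOH in THF/H2O at 0 °C returns to 13.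

Step 8 (chromene annulation). The boronic acid-mediated condensation may be sluggish with an iodophenol, and the ortho-prenyl phenol may cyclise in hot acid. The fallback sets out from 15. O-Alkylation with 3-chloro-3-methylbut-1-yne (K2CO3, KI, CuCl2 cat., acetone, reflux) gives the aryl 1,1-dimethylpropargyl ether F6. Heating in N,N-diethylaniline at 180 °C brings about propargyl Claisen rearrangement, 1,5-hydrogen shift and oxa-6π electrocyclisation to give 18.

**Further compounds**
F1 | step 9 | rac-2-[2,2-dimethyl-8-(3-methylbut-2-en-1-yl)-2H-chromen-6-yl]-5,7-bis(methoxymethoxy)-8-(3-methylbut-2-en-1-yl)chroman-4-one | CC(C)=CCc1cc(C2CC(=O)c3c(OCOC)cc(OCOC)c(CC=C(C)C)c3O2)cc2c1OC(C)(C)C=C2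
F2 | step 9 | (2R,4R)-2-[2,2-dimethyl-8-(3-methylbut-2-en-1-yl)-2H-chromen-6-yl]-5,7-bis(methoxymethoxy)-8-(3-methylbut-2-en-1-yl)chroman-4-ol | CC(C)=CCc1cc([C@H]2C[C@@H](O)c3c(OCOC)cc(OCOC)c(CC=C(C)C)c3O2)cc2c1OC(C)(C)C=C2
F3 | step 6 | methyl rac-2-hydroxy-5,7-bis(methoxymethoxy)-8-(3-methylbut-2-en-1-yl)-4-oxochromane-2-carboxylate | COC(=O)C1(O)CC(=O)c2c(OCOC)cc(OCOC)c(CC=C(C)C)c2O1
F4 | step 6 | methyl 5,7-bis(methoxymethoxy)-8-(3-methylbut-2-en-1-yl)-4-oxo-4H-chromene-2-carboxylate | COC(=O)C1=CC(=O)c2c(OCOC)cc(OCOC)c(CC=C(C)C)c2O1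
F5 | step 6 | methyl rac-5,7-bis(methoxymethoxy)-8-(3-methylbut-2-en-1-yl)-4-oxochromane-2-carboxylate | COC(=O)C1CC(=O)c2c(OCOC)cc(OCOC)c(CC=C(C)C)c2O1
F6 | step 8 | 4-iodo-1-[(2-methylbut-3-yn-2-yl)oxy]-2-(3-methylbut-2-en-1-yl)benzene | C#CC(C)(C)Oc1ccc(I)cc1CC=C(C)C
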